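The side chain is cut at C3 (side-chain atoms counted from the carbinol carbon on flavanone C8, which is C1). This carbon carries a 4-hydroxyphenyl ring and two two-carbon arms, C2–C1 and C4=C5, which correspond to the two olefinic carbons of a prochiral 3-arylcyclopropene once its ring C=C bond is opened. A single enantioselective ring-opening/cross-metathesis joins cyclopropene 7 to the (S)-homoallylic silyl ether 12 and delivers the E C4=C5 alkene, the C1=C2 vinyl group and the C3 stereocentre together. The precursor is a 3-(4-silyloxyphenyl)cycloprop-1-ene, made and used cold. The vinyl group later becomes the C1 carbinol on ring A, and the flavanone is closed through an asymmetric aryl addition to a chromone.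

Key step: step 9

Abbreviations: TBS = tert-butyldimethylsilyl, TIPS = triisopropylsilyl, MOM = methoxymethyl.
Assumption: the sense of induction of the chiral ruthenium carbene on this substrate class cannot be predicted; the ligand enantiomer that favours 3R is to be chosen by trial.
Remark: the cyclopropene phenol carries a TIPS instead of a TBS group, because only the bulkier aryl ether outlasts the carbonate methanolysis that removes the ring C–Si bond; the carbon skeletons of 7, 12 and 13 are unchanged.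

Step 1
Reactants: 1 4-hydroxybenzaldehyde
Product: 2 4-(TIPS-oxy)benzaldehyde
Conditions: TIPSCl, imidazole, DMF, rt
Reagents that add atoms: chlorotriisopropylsilane, CC(C)[Si](Cl)(C(C)C)C(C)C
Why: Standard O-silylation of a phenol gives an aryl ether robust enough for the basic methanolysis of step 4.

Step 2
Reactants: 2 4-(TIPS-oxy)benzaldehyde
Product: 3 N′-[(E)-4-(TIPS-oxy)benzylidene]-2-nitrobenzenesulfonohydrazide
Conditions: 2-nitrobenzenesulfonohydrazide, MeOH, 0 °C → rt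
Reagents that add atoms: 2-nitrobenzenesulfonohydrazide, NNS(=O)(=O)c1ccccc1[N+](=O)[O-]
Why: Condensation of the aldehyde with a sulfonyl hydrazide gives a storable hydrazone that serves as a masked aryldiazomethane.

Step 3
Reactants: 3 N′-[(E)-4-(TIPS-oxy)benzylidene]-2-nitrobenzenesulfonohydrazide; 4 trimethylsilylacetylene
Product: 6 trimethyl{3-[4-(TIPS-oxy)phenyl]cycloprop-1-en-1-yl}silane (racemic), via aryldiazomethane 5 (not isolated)
Conditions: NaH, CH2Cl2, 0 °C; then AgOTf (10 mol%), 4 (5 equiv), 25 °C, dark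
Reagents that add atoms: none
Why: Bamford–Stevens-type release of the diazoalkane from the sulfonylhydrazone salt at room temperature keeps its concentration low, and the silver carbene derived from it should undergo [2+1] cyclopropenation of the terminal silylalkyne; the C3 centre formed here is racemic and disappears as a stereocentre in step 4.

Step 4
Reactants: 6 trimethyl{3-[4-(TIPS-oxy)phenyl]cycloprop-1-en-1-yl}silane
Product: 7 3-[4-(TIPS-oxy)phenyl]cycloprop-1-ene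
Conditions: K2CO3 (20 mol%), MeOH/THF 1:1, 0 °C; cold pentane extraction; kept at −30 °C as a 0.1 M solution and used the same day
Reagents that add atoms: none
Why: Base-catalysed protodesilylation cleaves the ring C(sp2)–Si bond because of the high s-character of the cyclopropenyl carbon, while the aryl TIPS ether persists and the non-acidic C3–H prevents alkene migration.

Step 5
Reactants: 8 methyl 3-(4-hydroxyphenyl)propanoate
Product: 9 methyl 3-[4-(TBS-oxy)phenyl]propanoate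
Conditions: TBSCl, imidazole, DMF, rt
Reagents that add atoms: tert-butylchlorodimethylsilane, CC(C)(C)[Si](C)(C)Cl
Why: Standard O-silylation of the phenol.

Step 6
Reactants: 9 methyl 3-[4-(TBS-oxy)phenyl]propanoate
Product: 10 3-[4-(TBS-oxy)phenyl]propanal
Conditions: iBu2AlH (1.05 equiv), CH2Cl2, −78 °C; MeOH, then aq. potassium sodium tartrate
Reagents that add atoms: none
Why: Partial reduction of the methyl ester stops at the aldehyde because the aluminium hemiacetal is stable at −78 °C and collapses only on work-up.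

Step 7
Reactants: 10 3-[4-(TBS-oxy)phenyl]propanal
Product: 11 (3S)-1-[4-(TBS-oxy)phenyl]hex-5-en-3-ol
Conditions: allylSnBu3, (R)-BINOL (20 mol%), Ti(OiPr)4 (10 mol%), 4 Å molecular sieves, CH2Cl2, −20 °C
Reagents that add atoms: allyltributylstannane, C=CC[Sn](CCCC)(CCCC)CCCC
Why: Keck asymmetric allylation, in which the (R)-BINOL–titanium Lewis acid directs allyl transfer to the re face of the unbranched aldehyde and so sets the future C7 centre as S.

Step 8
Reactants: 11 (3S)-1-[4-(TBS-oxy)phenyl]hex-5-en-3-ol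
Product: 12 (3S)-3-(TBS-oxy)-1-[4-(TBS-oxy)phenyl]hex-5-ene
Conditions: TBSCl, imidazole, DMF, rt
Reagents that add atoms: tert-butylchlorodimethylsilane, CC(C)(C)[Si](C)(C)Cl
Why: Silylation of the secondary alcohol removes a free hydroxyl that could bind the metathesis catalyst and leaves the stereocentre untouched.

Step 9
Reactants: 7 3-[4-(TIPS-oxy)phenyl]cycloprop-1-ene; 12 (3S)-3-(TBS-oxy)-1-[4-(TBS-oxy)phenyl]hex-5-ene
Product: 13 (3R,4E,7S)-7-(TBS-oxy)-9-[4-(TBS-oxy)phenyl]-3-[4-(TIPS-oxy)phenyl]nona-1,4-diene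
Conditions: RuCl2(L*)(=CH-C6H4-2-OiPr) (5 mol%; L* = trans-1,3-bis(2-isopropylphenyl)-4,5-diphenylimidazolidin-2-ylidene, used as whichever enantiomer delivers (3R)-13), 12 (3 equiv, excess recovered), CH2Cl2, 0 °C; 7 added over 3 h as a cold 0.05 M solution
Reagents that add atoms: none
Why: Proposed new method: the ruthenium alkylidene Ru=CH–CH2R formed from 12 adds across the strained C=C of 7 on the face anti to the aryl group, the ruthenacyclobutane opens the three-membered ring so that CHR sits on one former alkene carbon (C4=C5) and a new alkylidene on the other, and a second molecule of 12 caps that carbon as the C1=C2 vinyl group while regenerating the first alkylidene, so the two partners combine 1:1 without a by-product. The closest known reaction type is the catalytic asymmetric ring-opening/cross-metathesis of 3,3-disubstituted cyclopropenes such as 3-methyl-3-phenylcyclopropene with terminal alkenes under chiral ruthenium carbenes; a cyclopropene with hydrogen on C3 is new to this reaction and can ene-dimerise, which is why 7 is fed slowly and cold into catalyst and excess 12. No ring is closed; the three-membered ring is opened. The new C3 centre is controlled by the chiral N-heterocyclic carbene alone, which selects one of the two enantiotopic alkene carbons of 7 for bonding to the alkylidene carbon, and the remote C7 silyl ether plays no part. The step needs enantiotopic-site selection, E geometry and cross- over homo-metathesis: the mirror plane through C3–H and the aryl group makes the first purely catalyst-controlled, the trans arrangement of substituents on the ruthenacyclobutane of a dichloride catalyst favours E, and the release of ring strain makes the opening irreversible while the branched vinyl group of 13 should re-enter the cycle far more slowly than unbranched 12.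

Step 10
Reactants: 13 (3R,4E,7S)-7-(TBS-oxy)-9-[4-(TBS-oxy)phenyl]-3-[4-(TIPS-oxy)phenyl]nona-1,4-diene
Product: 14 (3R,4E,7S)-7-(TBS-oxy)-9-[4-(TBS-oxy)phenyl]-3-[4-(TIPS-oxy)phenyl]non-4-en-1-ol
Conditions: 9-BBN, THF, 0 °C → rt; then aq. NaOAc, 30% H2O2, 0 °C → rt
Reagents that add atoms: hydrogen peroxide, OO
Why: Hydroboration–oxidation with the bulky dialkylborane is selective for the monosubstituted C1=C2 alkene over the 1,2-disubstituted C4=C5 alkene and places oxygen on the terminal carbon.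

Step 11
Reactants: 14 (3R,4E,7S)-7-(TBS-oxy)-9-[4-(TBS-oxy)phenyl]-3-[4-(TIPS-oxy)phenyl]non-4-en-1-ol
Product: 15 (3R,4E,7S)-7-(TBS-oxy)-9-[4-(TBS-oxy)phenyl]-3-[4-(TIPS-oxy)phenyl]non-4-enal
Conditions: Dess–Martin periodinane, NaHCO3, CH2Cl2, 0 °C → rt
Reagents that add atoms: none
Why: Dess–Martin oxidation of the primary alcohol under buffered, neutral conditions leaves the silyl ethers and the β-stereocentre, which is not enolisable, unchanged.

Step 12
Reactants: 16 5-methoxyresorcinol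
Product: 17 1-methoxy-3,5-bis(methoxymethoxy)benzene
Conditions: MOMCl, iPr2NEt, CH2Cl2, 0 °C → rt
Reagents that add atoms: chloromethyl methyl ether, COCCl
Why: Double O-alkylation installs two acetal ethers that protect the phenols and direct the later ring metalations.

Step 13
Reactants: 17 1-methoxy-3,5-bis(methoxymethoxy)benzene; 15 (3R,4E,7S)-7-(TBS-oxy)-9-[4-(TBS-oxy)phenyl]-3-[4-(TIPS-oxy)phenyl]non-4-enal
Product: 19 (1RS,3R,4E,7S)-1-[4-methoxy-2,6-bis(methoxymethoxy)phenyl]-7-(TBS-oxy)-9-[4-(TBS-oxy)phenyl]-3-[4-(TIPS-oxy)phenyl]non-4-en-1-ol (both C1 epimers), via aryllithium 18 (not isolated)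
Conditions: 17 (1.6 equiv), nBuLi, THF, 0 °C, 1 h; then 15, −78 °C; H2O
Reagents that add atoms: none
Why: Directed ortho-metalation occurs at the ring carbon between the two MOM ethers, the most acidic and doubly coordinated site, and the aryllithium adds 1,2 to the aldehyde; the C1 centre is formed without control and is erased in step 14.

Step 14
Reactants: 19 (1RS,3R,4E,7S)-1-[4-methoxy-2,6-bis(methoxymethoxy)phenyl]-7-(TBS-oxy)-9-[4-(TBS-oxy)phenyl]-3-[4-(TIPS-oxy)phenyl]non-4-en-1-ol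
Product: 20 (3R,4E,7S)-1-[4-methoxy-2,6-bis(methoxymethoxy)phenyl]-7-(TBS-oxy)-9-[4-(TBS-oxy)phenyl]-3-[4-(TIPS-oxy)phenyl]non-4-en-1-one
Conditions: Dess–Martin periodinane, NaHCO3, CH2Cl2, rt
Reagents that add atoms: none
Why: Dess–Martin oxidation of the benzylic alcohol converges both C1 epimers on one aryl ketone.

Step 15
Reactants: 20 (3R,4E,7S)-1-[4-methoxy-2,6-bis(methoxymethoxy)phenyl]-7-(TBS-oxy)-9-[4-(TBS-oxy)phenyl]-3-[4-(TIPS-oxy)phenyl]non-4-en-1-one
Product: 21 (1S,3R,4E,7S)-1-[4-methoxy-2,6-bis(methoxymethoxy)phenyl]-7-(TBS-oxy)-9-[4-(TBS-oxy)phenyl]-3-[4-(TIPS-oxy)phenyl]non-4-en-1-ol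
Conditions: (R)-2-methyl-CBS-oxazaborolidine (0.5 equiv), catecholborane (2 equiv), toluene, −78 → −40 °C; MeOH
Reagents that add atoms: none
Why: Corey–Bakshi–Shibata reduction, in which the (R)-oxazaborolidine treats the 2,6-dialkoxyaryl group as the large substituent and delivers hydride to give the 1S alcohol, while catecholborane at low temperature does not hydroborate the alkene.

Step 16
Reactants: 21 (1S,3R,4E,7S)-1-[4-methoxy-2,6-bis(methoxymethoxy)phenyl]-7-(TBS-oxy)-9-[4-(TBS-oxy)phenyl]-3-[4-(TIPS-oxy)phenyl]non-4-en-1-ol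
Product: 22 tert-butyl{[(1S,3R,4E,7S)-7-(TBS-oxy)-1-[4-methoxy-2,6-bis(methoxymethoxy)phenyl]-9-[4-(TBS-oxy)phenyl]-3-[4-(TIPS-oxy)phenyl]non-4-en-1-yl]oxy}dimethylsilane (the C1 TBS ether of 21)
Conditions: TBSOTf, 2,6-lutidine, CH2Cl2, −78 → 0 °C
Reagents that add atoms: tert-butyldimethylsilyl trifluoromethanesulfonate, CC(C)(C)[Si](C)(C)OS(=O)(=O)C(F)(F)F
Why: The silyl triflate silylates the hindered benzylic alcohol, which blocks alkoxide formation and benzylic ionisation in the steps that follow.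

Step 17
Reactants: 22 the C1 TBS ether of 21
Product: 24 1-{3-[(1S,3R,4E,7S)-1,7-bis(TBS-oxy)-9-[4-(TBS-oxy)phenyl]-3-[4-(TIPS-oxy)phenyl]non-4-en-1-yl]-6-methoxy-2,4-bis(methoxymethoxy)phenyl}ethan-1-one, via aryllithium 23 (not isolated)
Conditions: sBuLi, TMEDA, THF, −78 °C, 1 h; MeC(O)N(OMe)Me, −78 → −30 °C; H2O
Reagents that add atoms: N-methoxy-N-methylacetamide, CC(=O)N(C)OC
Why: A second directed ortho-metalation takes place at the ring position flanked by MOM and methoxy oxygens (the two open positions of ring A are equivalent), and the Weinreb ketone synthesis stops at the methyl ketone through its chelated tetrahedral intermediate.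

Step 18
Reactants: 24 the bis-MOM acetophenone
Product: 25 1-{3-[(1S,3R,4E,7S)-1,7-bis(TBS-oxy)-9-[4-(TBS-oxy)phenyl]-3-[4-(TIPS-oxy)phenyl]non-4-en-1-yl]-2,4-dihydroxy-6-methoxyphenyl}ethan-1-one
Conditions: TMSOTf, 2,2′-bipyridyl, CH2Cl2, 0 °C → rt; then H2O
Reagents that add atoms: none
Why: Silyl triflate/2,2′-bipyridyl cleavage converts aryl MOM ethers into aryl trimethylsilyl ethers that hydrolyse on work-up, and these buffered, non-protic conditions should spare the TBS and TIPS ethers.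

Step 19
Reactants: 25 the 2,4-dihydroxyacetophenone
Product: 26 1-{3-[(1S,3R,4E,7S)-1,7-bis(TBS-oxy)-9-[4-(TBS-oxy)phenyl]-3-[4-(TIPS-oxy)phenyl]non-4-en-1-yl]-2-hydroxy-6-methoxy-4-(TIPS-oxy)phenyl}ethan-1-one
Conditions: TIPSCl, imidazole, DMF, rt
Reagents that add atoms: chlorotriisopropylsilane, CC(C)[Si](Cl)(C(C)C)C(C)C
Why: Selective O-silylation caps only the 4-hydroxyl, because the 2-hydroxyl is held in a hydrogen bond to the acetyl group and stays free for ring closure.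

Step 20
Reactants: 26 the 2-hydroxy-4-(TIPS-oxy)acetophenone
Product: 28 8-[(1S,3R,4E,7S)-1,7-bis(TBS-oxy)-9-[4-(TBS-oxy)phenyl]-3-[4-(TIPS-oxy)phenyl]non-4-en-1-yl]-5-methoxy-7-(TIPS-oxy)-4H-chromen-4-one, via enaminone 27 (not isolated)
Conditions: Me2NCH(OMe)2, toluene, 80 °C; then AcOH, toluene, 60 °C
Reagents that add atoms: N,N-dimethylformamide dimethyl acetal, COC(OC)N(C)C
Why: Condensation of the methyl ketone with the amide acetal gives the enaminone, and acid-promoted 6-endo oxa-Michael addition of the phenol with loss of dimethylamine closes the pyranone ring (enaminone route to chromones).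

Step 21
Reactants: 28 the chromone; 29 [4-(TBS-oxy)phenyl]boronic acid
Product: 30 (2S)-8-[(1S,3R,4E,7S)-1,7-bis(TBS-oxy)-9-[4-(TBS-oxy)phenyl]-3-[4-(TIPS-oxy)phenyl]non-4-en-1-yl]-5-methoxy-2-[4-(TBS-oxy)phenyl]-7-(TIPS-oxy)-2,3-dihydro-4H-chromen-4-one
Conditions: [Rh(OH)(cod)]2 (3 mol%), (S)-6,6′-dimethoxy-2,2′-bis[bis(3,4,5-trifluorophenyl)phosphino]biphenyl (6.6 mol%), 29 (3 equiv), toluene/H2O 10:1, 40 °C
Reagents that add atoms: none
Why: Hayashi–Miyaura rhodium-catalysed asymmetric 1,4-addition of the arylboronic acid to the chromone, in which the chiral bisphosphine on the aryl–rhodium species selects the face of C2; the (S) ligand is expected to give 2S by analogy with cyclic enones, and the isolated alkene and silyl ethers are inert.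

Step 22
Reactants: 30 the hexasilylated flavanone
Product: 31 (2S)-8-[(1S,3R,4E,7S)-1,7-dihydroxy-3,9-bis(4-hydroxyphenyl)non-4-en-1-yl]-7-hydroxy-2-(4-hydroxyphenyl)-5-methoxy-2,3-dihydro-4H-chromen-4-one (target)
Conditions: TBAF/AcOH (1:1, 12 equiv), THF, 0 → 45 °C
Reagents that add atoms: none
Why: Fluoride-mediated desilylation removes all six silyl ethers, and the acetic acid buffer keeps the phenols protonated so that the flavanone C2 centre is not opened by a retro-oxa-Michael reaction.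

Compound list
1 | 4-hydroxybenzaldehyde | O=Cc1ccc(O)cc1 | starting material
2 | 4-(TIPS-oxy)benzaldehyde | O=Cc1ccc(O[Si](C(C)C)(C(C)C)C(C)C)cc1 | intermediate
3 | N′-[(E)-4-(TIPS-oxy)benzylidene]-2-nitrobenzenesulfonohydrazide | CC(C)[Si](Oc1ccc(/C=N/NS(=O)(=O)c2ccccc2[N+](=O)[O-])cc1)(C(C)C)C(C)C | intermediate
4 | trimethylsilylacetylene | C#C[Si](C)(C)C | starting material
5 | [4-(TIPS-oxy)phenyl]diazomethane | [N-]=[N+]=Cc1ccc(O[Si](C(C)C)(C(C)C)C(C)C)cc1 | intermediate (not isolated)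
6 | trimethyl{3-[4-(TIPS-oxy)phenyl]cycloprop-1-en-1-yl}silane (racemic) | C[Si](C)(C)C1=CC1c1ccc(O[Si](C(C)C)(C(C)C)C(C)C)cc1 | intermediate
7 | 3-[4-(TIPS-oxy)phenyl]cycloprop-1-ene | C1=CC1c1ccc(O[Si](C(C)C)(C(C)C)C(C)C)cc1 | intermediate
8 | methyl 3-(4-hydroxyphenyl)propanoate | COC(=O)CCc1ccc(O)cc1 | starting material
9 | methyl 3-[4-(TBS-oxy)phenyl]propanoate | COC(=O)CCc1ccc(O[Si](C)(C)C(C)(C)C)cc1 | intermediate
10 | 3-[4-(TBS-oxy)phenyl]propanal | O=CCCc1ccc(O[Si](C)(C)C(C)(C)C)cc1 | intermediate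
11 | (3S)-1-[4-(TBS-oxy)phenyl]hex-5-en-3-ol | C=CC[C@@H](O)CCc1ccc(O[Si](C)(C)C(C)(C)C)cc1 | intermediate
12 | (3S)-3-(TBS-oxy)-1-[4-(TBS-oxy)phenyl]hex-5-ene | C=CC[C@@H](O[Si](C)(C)C(C)(C)C)CCc1ccc(O[Si](C)(C)C(C)(C)C)cc1 | intermediate
13 | (3R,4E,7S)-7-(TBS-oxy)-9-[4-(TBS-oxy)phenyl]-3-[4-(TIPS-oxy)phenyl]nona-1,4-diene | C=C[C@H](/C=C/C[C@@H](O[Si](C)(C)C(C)(C)C)CCc1ccc(O[Si](C)(C)C(C)(C)C)cc1)c1ccc(O[Si](C(C)C)(C(C)C)C(C)C)cc1 | intermediate
14 | (3R,4E,7S)-7-(TBS-oxy)-9-[4-(TBS-oxy)phenyl]-3-[4-(TIPS-oxy)phenyl]non-4-en-1-ol | OCC[C@H](/C=C/C[C@@H](O[Si](C)(C)C(C)(C)C)CCc1ccc(O[Si](C)(C)C(C)(C)C)cc1)c1ccc(O[Si](C(C)C)(C(C)C)C(C)C)cc1 | intermediate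
15 | (3R,4E,7S)-7-(TBS-oxy)-9-[4-(TBS-oxy)phenyl]-3-[4-(TIPS-oxy)phenyl]non-4-enal | O=CC[C@H](/C=C/C[C@@H](O[Si](C)(C)C(C)(C)C)CCc1ccc(O[Si](C)(C)C(C)(C)C)cc1)c1ccc(O[Si](C(C)C)(C(C)C)C(C)C)cc1 | intermediate
16 | 5-methoxyresorcinol | COc1cc(O)cc(O)c1 | starting material
17 | 1-methoxy-3,5-bis(methoxymethoxy)benzene | COCOc1cc(OC)cc(OCOC)c1 | intermediate
18 | [4-methoxy-2,6-bis(methoxymethoxy)phenyl]lithium | COCOc1cc(OC)cc(OCOC)c1[Li] | intermediate (not isolated)
19 | (1RS,3R,4E,7S)-1-[4-methoxy-2,6-bis(methoxymethoxy)phenyl]-7-(TBS-oxy)-9-[4-(TBS-oxy)phenyl]-3-[4-(TIPS-oxy)phenyl]non-4-en-1-ol | COCOc1cc(OC)cc(OCOC)c1C(O)C[C@H](/C=C/C[C@@H](O[Si](C)(C)C(C)(C)C)CCc2ccc(O[Si](C)(C)C(C)(C)C)cc2)c2ccc(O[Si](C(C)C)(C(C)C)C(C)C)cc2 | intermediate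
20 | (3R,4E,7S)-1-[4-methoxy-2,6-bis(methoxymethoxy)phenyl]-7-(TBS-oxy)-9-[4-(TBS-oxy)phenyl]-3-[4-(TIPS-oxy)phenyl]non-4-en-1-one | COCOc1cc(OC)cc(OCOC)c1C(=O)C[C@H](/C=C/C[C@@H](O[Si](C)(C)C(C)(C)C)CCc2ccc(O[Si](C)(C)C(C)(C)C)cc2)c2ccc(O[Si](C(C)C)(C(C)C)C(C)C)cc2 | intermediate
21 | (1S,3R,4E,7S)-1-[4-methoxy-2,6-bis(methoxymethoxy)phenyl]-7-(TBS-oxy)-9-[4-(TBS-oxy)phenyl]-3-[4-(TIPS-oxy)phenyl]non-4-en-1-ol | COCOc1cc(OC)cc(OCOC)c1[C@@H](O)C[C@H](/C=C/C[C@@H](O[Si](C)(C)C(C)(C)C)CCc2ccc(O[Si](C)(C)C(C)(C)C)cc2)c2ccc(O[Si](C(C)C)(C(C)C)C(C)C)cc2 | intermediate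
22 | C1 TBS ether of 21: (1S,3R,4E,7S)-1,7-bis(TBS-oxy)-1-[4-methoxy-2,6-bis(methoxymethoxy)phenyl]-9-[4-(TBS-oxy)phenyl]-3-[4-(TIPS-oxy)phenyl]non-4-ene | COCOc1cc(OC)cc(OCOC)c1[C@@H](O[Si](C)(C)C(C)(C)C)C[C@H](/C=C/C[C@@H](O[Si](C)(C)C(C)(C)C)CCc2ccc(O[Si](C)(C)C(C)(C)C)cc2)c2ccc(O[Si](C(C)C)(C(C)C)C(C)C)cc2 | intermediate
23 | ring-A aryllithium of 22, lithium on the carbon between a MOM ether and the methoxy group | COCOc1c([Li])c(OC)cc(OCOC)c1[C@@H](O[Si](C)(C)C(C)(C)C)C[C@H](/C=C/C[C@@H](O[Si](C)(C)C(C)(C)C)CCc2ccc(O[Si](C)(C)C(C)(C)C)cc2)c2ccc(O[Si](C(C)C)(C(C)C)C(C)C)cc2 | intermediate (not isolated)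
24 | 1-{3-[(1S,3R,4E,7S)-1,7-bis(TBS-oxy)-9-[4-(TBS-oxy)phenyl]-3-[4-(TIPS-oxy)phenyl]non-4-en-1-yl]-6-methoxy-2,4-bis(methoxymethoxy)phenyl}ethan-1-one | COCOc1c(C(C)=O)c(OC)cc(OCOC)c1[C@@H](O[Si](C)(C)C(C)(C)C)C[C@H](/C=C/C[C@@H](O[Si](C)(C)C(C)(C)C)CCc2ccc(O[Si](C)(C)C(C)(C)C)cc2)c2ccc(O[Si](C(C)C)(C(C)C)C(C)C)cc2 | intermediate
25 | 1-{3-[(1S,3R,4E,7S)-1,7-bis(TBS-oxy)-9-[4-(TBS-oxy)phenyl]-3-[4-(TIPS-oxy)phenyl]non-4-en-1-yl]-2,4-dihydroxy-6-methoxyphenyl}ethan-1-one | CC(=O)c1c(O)c([C@@H](O[Si](C)(C)C(C)(C)C)C[C@H](/C=C/C[C@@H](O[Si](C)(C)C(C)(C)C)CCc2ccc(O[Si](C)(C)C(C)(C)C)cc2)c2ccc(O[Si](C(C)C)(C(C)C)C(C)C)cc2)c(O)cc1OC | intermediate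
26 | 1-{3-[(1S,3R,4E,7S)-1,7-bis(TBS-oxy)-9-[4-(TBS-oxy)phenyl]-3-[4-(TIPS-oxy)phenyl]non-4-en-1-yl]-2-hydroxy-6-methoxy-4-(TIPS-oxy)phenyl}ethan-1-one | CC(=O)c1c(O)c([C@@H](O[Si](C)(C)C(C)(C)C)C[C@H](/C=C/C[C@@H](O[Si](C)(C)C(C)(C)C)CCc2ccc(O[Si](C)(C)C(C)(C)C)cc2)c2ccc(O[Si](C(C)C)(C(C)C)C(C)C)cc2)c(O[Si](C(C)C)(C(C)C)C(C)C)cc1OC | intermediate
27 | (E)-3-(dimethylamino)-1-{3-[(1S,3R,4E,7S)-1,7-bis(TBS-oxy)-9-[4-(TBS-oxy)phenyl]-3-[4-(TIPS-oxy)phenyl]non-4-en-1-yl]-2-hydroxy-6-methoxy-4-(TIPS-oxy)phenyl}prop-2-en-1-one | CN(C)/C=C/C(=O)c1c(O)c([C@@H](O[Si](C)(C)C(C)(C)C)C[C@H](/C=C/C[C@@H](O[Si](C)(C)C(C)(C)C)CCc2ccc(O[Si](C)(C)C(C)(C)C)cc2)c2ccc(O[Si](C(C)C)(C(C)C)C(C)C)cc2)c(O[Si](C(C)C)(C(C)C)C(C)C)cc1OC | intermediate (not isolated)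
28 | 8-[(1S,3R,4E,7S)-1,7-bis(TBS-oxy)-9-[4-(TBS-oxy)phenyl]-3-[4-(TIPS-oxy)phenyl]non-4-en-1-yl]-5-methoxy-7-(TIPS-oxy)-4H-chromen-4-one | COc1cc(O[Si](C(C)C)(C(C)C)C(C)C)c([C@@H](O[Si](C)(C)C(C)(C)C)C[C@H](/C=C/C[C@@H](O[Si](C)(C)C(C)(C)C)CCc2ccc(O[Si](C)(C)C(C)(C)C)cc2)c2ccc(O[Si](C(C)C)(C(C)C)C(C)C)cc2)c2occc(=O)c12 | intermediate
29 | [4-(TBS-oxy)phenyl]boronic acid | CC(C)(C)[Si](C)(C)Oc1ccc(B(O)O)cc1 | starting material
30 | (2S)-8-[(1S,3R,4E,7S)-1,7-bis(TBS-oxy)-9-[4-(TBS-oxy)phenyl]-3-[4-(TIPS-oxy)phenyl]non-4-en-1-yl]-5-methoxy-2-[4-(TBS-oxy)phenyl]-7-(TIPS-oxy)-2,3-dihydro-4H-chromen-4-one | COc1cc(O[Si](C(C)C)(C(C)C)C(C)C)c([C@@H](O[Si](C)(C)C(C)(C)C)C[C@H](/C=C/C[C@@H](O[Si](C)(C)C(C)(C)C)CCc2ccc(O[Si](C)(C)C(C)(C)C)cc2)c2ccc(O[Si](C(C)C)(C(C)C)C(C)C)cc2)c2c1C(=O)C[C@@H](c1ccc(O[Si](C)(C)C(C)(C)C)cc1)O2 | intermediate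
31 | (2S)-8-[(1S,3R,4E,7S)-1,7-dihydroxy-3,9-bis(4-hydroxyphenyl)non-4-en-1-yl]-7-hydroxy-2-(4-hydroxyphenyl)-5-methoxy-2,3-dihydro-4H-chromen-4-one | COc1cc(O)c([C@@H](O)C[C@H](/C=C/C[C@@H](O)CCc2ccc(O)cc2)c2ccc(O)cc2)c2c1C(=O)C[C@@H](c1ccc(O)cc1)O2 | target

Total step count: 22.
Longest linear sequence: 17 steps (steps 1–4, 9–11, 13–22; from 1 through 2, 3, 6, 7, 13, 14, 15, 19, 20, 21, 22, 24, 25, 26, 28 and 30 to 31).

Steps most likely to fail

Step 9. The cyclopropene may be consumed by ene dimerisation or ring-opening oligomerisation before cross-metathesis, and the catalyst may discriminate poorly between the two enantiotopic alkene carbons or between E and Z ring-opening. The fallback, with known chemistry only, is an enantioselective copper-catalysed SN2′ allylic substitution. Setting out from 12, cross-metathesis with pinacol vinylboronate (RuCl2(H2IMes)(=CH-C6H4-2-OiPr), CH2Cl2, 40 °C) would give the (E)-alkenyl pinacol boronate F1. In parallel, aldehyde 2 would be converted by Horner–Wadsworth–Emmons olefination (triethyl phosphonoacetate, NaH, THF) into the ethyl (E)-cinnamate F2, reduced with iBu2AlH to the cinnamyl alcohol F3 and phosphorylated (ClP(O)(OEt)2, pyridine) to the allylic diethyl phosphate F4. Coupling of F1 with F4 under a chiral sulfonate-bearing N-heterocyclic carbene–copper catalyst (imidazolinium salt, CuCl, NaOMe, THF) should deliver the alkenyl group to the benzylic carbon with allylic transposition and so give 13, where the route is rejoined.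

Step 3. The unstabilised aryl carbene may dimerise to azine or stilbene, or the silver salt may divert the terminal alkyne, faster than [2+1] addition takes place. The fallback builds the ring by halocarbene chemistry. Setting out from 2, Wittig reaction with Ph3P=CHBr (from (bromomethyl)triphenylphosphonium bromide and KOtBu, THF, −78 °C) would give the β-bromostyrene F5 as an E/Z mixture, both isomers being usable. Dibromocarbene addition (CHBr3, KOtBu, pentane, −10 °C → rt) would give the 1,1,2-tribromo-3-arylcyclopropane F6. Treatment with MeLi (2.2 equiv, Et2O, −78 °C; then MeOH) would bring about 1,2-debromination and bromine–lithium exchange to the 1-lithiocyclopropene, whose protonation gives 7 directly, so that 3 to 6 are bypassed.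

Step 17. Proton abstraction at the doubly activated C3–H or at the silyloxy-bearing benzylic carbon may compete with ring lithiation, and the hindered aryllithium may deprotonate the amide instead of adding to it. The fallback avoids strong base. Setting out from 22, N-bromosuccinimide (1.0 equiv, CH2Cl2, −78 °C) should brominate one of the two equivalent open positions of the trioxygenated ring A to give the aryl bromide F7. Stille coupling with tributyl(1-ethoxyvinyl)stannane (Pd(PPh3)4, toluene, 90 °C) would give the aryl enol ether F8, and brief hydrolysis (pyridinium p-toluenesulfonate, wet acetone, rt) would give 24, where the route is rejoined.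

Further compounds
F1 | step 9 | 2-[(1E,4S)-4-(TBS-oxy)-6-[4-(TBS-oxy)phenyl]hex-1-en-1-yl]-4,4,5,5-tetramethyl-1,3,2-dioxaborolane | CC1(C)OB(/C=C/C[C@@H](O[Si](C)(C)C(C)(C)C)CCc2ccc(O[Si](C)(C)C(C)(C)C)cc2)OC1(C)C
F2 | step 9 | ethyl (E)-3-[4-(TIPS-oxy)phenyl]prop-2-enoate | CCOC(=O)/C=C/c1ccc(O[Si](C(C)C)(C(C)C)C(C)C)cc1
F3 | step 9 | (E)-3-[4-(TIPS-oxy)phenyl]prop-2-en-1-ol | OC/C=C/c1ccc(O[Si](C(C)C)(C(C)C)C(C)C)cc1
F4 | step 9 | diethyl (E)-3-[4-(TIPS-oxy)phenyl]prop-2-en-1-yl phosphate | CCOP(=O)(OCC)OC/C=C/c1ccc(O[Si](C(C)C)(C(C)C)C(C)C)cc1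
F5 | step 3 | 1-(2-bromoethenyl)-4-(TIPS-oxy)benzene (E/Z mixture) | BrC=Cc1ccc(O[Si](C(C)C)(C(C)C)C(C)C)cc1
F6 | step 3 | 1,1,2-tribromo-3-[4-(TIPS-oxy)phenyl]cyclopropane (diastereomer mixture) | BrC1C(c2ccc(O[Si](C(C)C)(C(C)C)C(C)C)cc2)C1(Br)Br
F7 | step 17 | (1S,3R,4E,7S)-1-[3-bromo-4-methoxy-2,6-bis(methoxymethoxy)phenyl]-1,7-bis(TBS-oxy)-9-[4-(TBS-oxy)phenyl]-3-[4-(TIPS-oxy)phenyl]non-4-ene | COCOc1c(Br)c(OC)cc(OCOC)c1[C@@H](O[Si](C)(C)C(C)(C)C)C[C@H](/C=C/C[C@@H](O[Si](C)(C)C(C)(C)C)CCc2ccc(O[Si](C)(C)C(C)(C)C)cc2)c2ccc(O[Si](C(C)C)(C(C)C)C(C)C)cc2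
F8 | step 17 | (1S,3R,4E,7S)-1-[3-(1-ethoxyethenyl)-4-methoxy-2,6-bis(methoxymethoxy)phenyl]-1,7-bis(TBS-oxy)-9-[4-(TBS-oxy)phenyl]-3-[4-(TIPS-oxy)phenyl]non-4-ene | COCOc1c(C(=C)OCC)c(OC)cc(OCOC)c1[C@@H](O[Si](C)(C)C(C)(C)C)C[C@H](/C=C/C[C@@H](O[Si](C)(C)C(C)(C)C)CCc2ccc(O[Si](C)(C)C(C)(C)C)cc2)c2ccc(O[Si](C(C)C)(C(C)C)C(C)C)cc2
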